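**Retrosynthetic overview**

1. The lactone is the only ring and closes last: four C–Bpin bonds serve as masked hydroxyls, and after oxidation the C5–OH lactonises onto a Z-enoate (no protecting groups).
2. C3–C4: site-selective sp3–sp2 coupling of the single primary C–B bond of a vicinal bis(boronate) with ethyl (Z)-3-iodoacrylate (new variant), run after the alkene diboration that sets C5.
3. C7–C8: stereospecific 1,2-boronate rearrangement with a (−)-sparteine-lithiated butenyl benzoate at the primary boron of a 1,2,4-tris(boronate) (sets C7); C9 comes from alkene diboration.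
4. C11–C12 and C9–C10: palladium-induced 1,2-shift of nonyl from boron to carbon in a three-component conjunctive coupling of nonyl-Bpin, vinylmagnesium bromide and vinyl bromide (sets C11).
5. C12–C13: Matteson CH2 insertion (again a 1,2-shift) on octyl-Bpin from oct-1-ene; carbon sources are oct-1-ene, BrCH2Cl, CH2=CHMgBr, CH2=CHBr, but-3-en-1-ol and ethyl (Z)-3-iodoacrylate.

Numbering used below: C1–C20 of the seco-acid (C1 = lactone carbonyl, C5 = ring CH–O, C7/C9/C11 = carbinols, C12–C20 = nonyl). The target SMILES is read as (6S)-6-[(2S,4R,6S)-2,4,6-trihydroxypentadecyl]-5,6-dihydro-2H-pyran-2-one, an all-anti 1,3-polyol. Bpin = 4,4,5,5-tetramethyl-1,3,2-dioxaborolan-2-yl.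

Assumption: (S,S)-L* [the (S,S)-TADDOL-derived phenylphosphonite with 3,5-diisopropylphenyl groups, the sense that gives an (R)-1,2-diol from a simple 1-alkene] and (Sp,Sp)-M* [the MandyPhos ligand 1,1'-bis[(R)-α-(dimethylamino)benzyl]-2,2'-bis(diphenylphosphino)ferrocene, Fe[C5H3(PPh2)(CH(NMe2)Ph)]2] are taken to give the configurations drawn; if the sense of either is the opposite, its enantiomer is used and the products are as drawn.

**Route**

Step 1
Reactants: 1 oct-1-ene
Product: 4 4,4,5,5-tetramethyl-2-nonyl-1,3,2-dioxaborolane (nonyl-Bpin), via octyl-Bpin 2 (not isolated), via chloromethyl ate complex 3 (not isolated)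
Conditions: HBpin, [Ir(cod)Cl]2 (1 mol%), dppm (2 mol%), THF, rt; then BrCH2Cl, n-BuLi, −78 °C → rt
Reagents that add atoms: pinacolborane, [H]B1OC(C)(C)C(C)(C)O1; bromochloromethane, ClCBr
Why: Iridium-catalysed anti-Markovnikov hydroboration gives 2, then Matteson homologation: LiCH2Cl adds to boron and the octyl group makes a 1,2-shift from boron to carbon as chloride leaves (no stereocentre).

Step 2
Reactants: 4 nonyl-Bpin
Product: 6 2-[(4S)-tridec-1-en-4-yl]-4,4,5,5-tetramethyl-1,3,2-dioxaborolane, via ethenyl ate complex 5 (not isolated)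
Conditions: CH2=CHMgBr (1.1 equiv), NaOTf (2 equiv), THF, 0 °C → rt; then Pd(OAc)2 (2 mol%), (Sp,Sp)-M* (2.4 mol%), CH2=CHBr (1.2 equiv, 1 M in THF), THF/DMSO, 40 °C, sealed vessel
Reagents that add atoms: vinylmagnesium bromide, C=C[Mg]Br; vinyl bromide, C=CBr
Why: Conjunctive cross-coupling: the alkenyl complex of divalent palladium formed by oxidative addition of vinyl bromide to zerovalent palladium binds the vinyl group of ate complex 5, the nonyl group then shifts from boron to the α-carbon anti to palladium (palladium-induced 1,2-metallate rearrangement) and reductive elimination joins the β-carbon to the second vinyl group, with the chiral bisphosphine choosing the alkene face so that C11 is set by catalyst control.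

Step 3
Reactants: 6 2-[(4S)-tridec-1-en-4-yl]-4,4,5,5-tetramethyl-1,3,2-dioxaborolane
Product: 7 2,2',2''-[(2S,4S)-tridecane-1,2,4-triyl]tris(4,4,5,5-tetramethyl-1,3,2-dioxaborolane)
Conditions: B2pin2, Pt(dba)3 (1 mol%), (S,S)-L* (1.2 mol%), THF, 60 °C
Reagents that add atoms: bis(pinacolato)diboron, CC1(C)OB(OC1(C)C)B1OC(C)(C)C(C)(C)O1
Why: Platinum-catalysed enantioselective syn-1,2-diboration (B–B oxidative addition to zerovalent platinum, alkene insertion, reductive elimination); the chiral phosphonite selects the alkene face, so C9 is set by catalyst control, with the 1,3-related C11 centre too remote to override it.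

Step 4
Reactants: 8 but-3-en-1-ol
Product: 9 but-3-en-1-yl 2,4,6-triisopropylbenzoate
Conditions: 2,4,6-triisopropylbenzoic acid, PPh3, DIAD, THF, 0 °C → rt
Reagents that add atoms: 2,4,6-triisopropylbenzoic acid, CC(C)c1cc(C(C)C)c(C(=O)O)c(C(C)C)c1
Why: Mitsunobu esterification of the primary alcohol gives the hindered benzoate that directs α-lithiation and acts as leaving group in the 1,2-shift of step 5; no stereocentre is formed.

Step 5
Reactants: 7 2,2',2''-[(2S,4S)-tridecane-1,2,4-triyl]tris(4,4,5,5-tetramethyl-1,3,2-dioxaborolane); 9 but-3-en-1-yl 2,4,6-triisopropylbenzoate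
Product: 12 2,2',2''-[(4S,6R,8S)-heptadec-1-ene-4,6,8-triyl]tris(4,4,5,5-tetramethyl-1,3,2-dioxaborolane), via lithiated benzoate 10 (not isolated), via triboronate ate complex 11 (not isolated)
Conditions: 9 (1.2 equiv), s-BuLi, (−)-sparteine, Et2O, −78 °C, 4 h; then 7, −78 °C, 1 h; then reflux, 2 h
Reagents that add atoms: none
Why: Regioselective lithiation–borylation: Hoppe-type sparteine-mediated deprotonation of 9 gives the (S)-carbenoid 10, which adds with retention only to the unhindered primary boron of the vicinal bis(boronate) unit, and the stereospecific 1,2-shift of C8 from boron to carbon anti to the departing benzoate (inversion at the carbenoid carbon) sets C7 by reagent control.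

Step 6
Reactants: 12 2,2',2''-[(4S,6R,8S)-heptadec-1-ene-4,6,8-triyl]tris(4,4,5,5-tetramethyl-1,3,2-dioxaborolane); 13 ethyl (Z)-3-iodoprop-2-enoate
Product: 15 ethyl (2Z,5R,7S,9R,11S)-5,7,9,11-tetrakis(4,4,5,5-tetramethyl-1,3,2-dioxaborolan-2-yl)icos-2-enoate, via pentakis(boronate) 14 (not isolated)
Conditions: B2pin2, Pt(dba)3 (2 mol%), (S,S)-L* (2.4 mol%), THF, 60 °C; then 13, Pd(OAc)2 (3 mol%), RuPhos (3.5 mol%), K3PO4, THF/H2O (10:1), 45 °C
Reagents that add atoms: bis(pinacolato)diboron, CC1(C)OB(OC1(C)C)B1OC(C)(C)C(C)(C)O1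
Why: Proposed new method: site-selective Suzuki–Miyaura coupling of the one primary C–B bond of a 1,2,4,6,8-pentakis(boronic ester) with a base-sensitive (Z)-β-iodoacrylate, run in the pot of the catalyst-controlled syn-diboration that sets C5; hydroxide or phosphate adds to the primary boron and the vicinal secondary Bpin bridges this ate complex, so only this C–B bond transmetalates to the alkenyl complex of divalent palladium formed by stereoretentive oxidative addition of 13, and reductive elimination forms C3–C4 with the Z geometry of the future ring alkene retained, the isolated secondary boronates at C7, C9 and C11 being inert; the closest known reactions are the one-pot alkene diboration/cross-coupling of vicinal bis(boronates) with aryl and simple alkenyl halides and the B-alkyl Suzuki coupling of (Z)-3-iodoacrylates with alkyl-9-BBN reagents.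

Step 7
Reactants: 15 ethyl (2Z,5R,7S,9R,11S)-5,7,9,11-tetrakis(4,4,5,5-tetramethyl-1,3,2-dioxaborolan-2-yl)icos-2-enoate
Product: 17 (6S)-6-[(2S,4R,6S)-2,4,6-trihydroxypentadecyl]-5,6-dihydro-2H-pyran-2-one, via tetrol ester 16 (not isolated)
Conditions: NaBO3·4H2O (10 equiv), THF/H2O (1:1), 0 °C → rt; then PPTS (cat.), CH2Cl2, rt
Reagents that add atoms: sodium perborate tetrahydrate, [Na+].[O-]OB=O.O.O.O.O
Why: Perborate oxidation converts all four C–B bonds into C–OH with retention (1,2-shift of carbon from boron to oxygen), and in tetrol ester 16 only the C5 hydroxyl can close a six-membered ring onto the Z-enoate, so lactonisation (completed by mild acid) gives the target with all four stereocentres untouched.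

**Compound list**

1 | oct-1-ene | CCCCCCC=C | starting material
2 | 4,4,5,5-tetramethyl-2-octyl-1,3,2-dioxaborolane (octyl-Bpin) | CCCCCCCCB1OC(C)(C)C(C)(C)O1 | intermediate (not isolated)
3 | lithium 2-(chloromethyl)-4,4,5,5-tetramethyl-2-octyl-1,3,2-dioxaborolan-2-uide (chloromethyl ate complex) | [Li+].CCCCCCCC[B-]1(CCl)OC(C)(C)C(C)(C)O1 | intermediate (not isolated)
4 | 4,4,5,5-tetramethyl-2-nonyl-1,3,2-dioxaborolane (nonyl-Bpin) | CCCCCCCCCB1OC(C)(C)C(C)(C)O1 | intermediate
5 | bromomagnesium 2-ethenyl-4,4,5,5-tetramethyl-2-nonyl-1,3,2-dioxaborolan-2-uide (ethenyl ate complex) | Br[Mg+].CCCCCCCCC[B-]1(C=C)OC(C)(C)C(C)(C)O1 | intermediate (not isolated)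
6 | 2-[(4S)-tridec-1-en-4-yl]-4,4,5,5-tetramethyl-1,3,2-dioxaborolane | CCCCCCCCC[C@H](B1OC(C)(C)C(C)(C)O1)CC=C | intermediate
7 | 2,2',2''-[(2S,4S)-tridecane-1,2,4-triyl]tris(4,4,5,5-tetramethyl-1,3,2-dioxaborolane) | CCCCCCCCC[C@H](B1OC(C)(C)C(C)(C)O1)C[C@@H](B1OC(C)(C)C(C)(C)O1)CB1OC(C)(C)C(C)(C)O1 | intermediate
8 | but-3-en-1-ol | C=CCCO | starting material
9 | but-3-en-1-yl 2,4,6-triisopropylbenzoate | C=CCCOC(=O)c1c(C(C)C)cc(C(C)C)cc1C(C)C | intermediate
10 | (1S)-1-lithiobut-3-en-1-yl 2,4,6-triisopropylbenzoate, as its (−)-sparteine complex | [Li][C@@H](CC=C)OC(=O)c1c(C(C)C)cc(C(C)C)cc1C(C)C | intermediate (not isolated)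
11 | lithium ate complex of 7 at its primary (C1) boron with the (1S)-1-(2,4,6-triisopropylbenzoyloxy)but-3-en-1-yl group of 10 (triboronate ate complex) | [Li+].CCCCCCCCC[C@H](B1OC(C)(C)C(C)(C)O1)C[C@@H](B1OC(C)(C)C(C)(C)O1)C[B-]1(OC(C)(C)C(C)(C)O1)[C@@H](CC=C)OC(=O)c1c(C(C)C)cc(C(C)C)cc1C(C)C | intermediate (not isolated)
12 | 2,2',2''-[(4S,6R,8S)-heptadec-1-ene-4,6,8-triyl]tris(4,4,5,5-tetramethyl-1,3,2-dioxaborolane) | CCCCCCCCC[C@H](B1OC(C)(C)C(C)(C)O1)C[C@@H](B1OC(C)(C)C(C)(C)O1)C[C@H](B1OC(C)(C)C(C)(C)O1)CC=C | intermediate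
13 | ethyl (Z)-3-iodoprop-2-enoate | CCOC(=O)/C=C\I | starting material
14 | 2,2',2'',2''',2''''-[(2S,4R,6R,8S)-heptadecane-1,2,4,6,8-pentayl]pentakis(4,4,5,5-tetramethyl-1,3,2-dioxaborolane) | CCCCCCCCC[C@H](B1OC(C)(C)C(C)(C)O1)C[C@@H](B1OC(C)(C)C(C)(C)O1)C[C@H](B1OC(C)(C)C(C)(C)O1)C[C@@H](B1OC(C)(C)C(C)(C)O1)CB1OC(C)(C)C(C)(C)O1 | intermediate (not isolated)
15 | ethyl (2Z,5R,7S,9R,11S)-5,7,9,11-tetrakis(4,4,5,5-tetramethyl-1,3,2-dioxaborolan-2-yl)icos-2-enoate | CCCCCCCCC[C@H](B1OC(C)(C)C(C)(C)O1)C[C@@H](B1OC(C)(C)C(C)(C)O1)C[C@H](B1OC(C)(C)C(C)(C)O1)C[C@@H](B1OC(C)(C)C(C)(C)O1)C/C=C\C(=O)OCC | intermediate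
16 | ethyl (2Z,5S,7R,9R,11S)-5,7,9,11-tetrahydroxyicos-2-enoate | CCCCCCCCC[C@H](O)C[C@@H](O)C[C@H](O)C[C@@H](O)C/C=C\C(=O)OCC | intermediate (not isolated)
17 | (6S)-6-[(2S,4R,6S)-2,4,6-trihydroxypentadecyl]-5,6-dihydro-2H-pyran-2-one | CCCCCCCCC[C@H](O)C[C@@H](O)C[C@H](O)C[C@@H]1CC=CC(=O)O1 | target

**Step count and risks**

Total steps: 7. Longest linear sequence: 6 (oct-1-ene → 4 → 6 → 7 → 12 → 15 → 17); the branch from but-3-en-1-ol is 4 steps long (8 → 9 → 12 → 15 → 17).

Steps most likely to fail: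

Step 6 (proposed new coupling). The risks are base-induced loss of HI from 13 to give ethyl propiolate, Z→E isomerisation, protodeboronation, and coupling that is too slow at a temperature the iodoacrylate tolerates. The fallback uses known chemistry, sets out from 12 and returns at 17. Perborate oxidation of 12 gives (4R,6R,8S)-heptadec-1-ene-4,6,8-triol F1. Silylation (TBSOTf, 2,6-lutidine, CH2Cl2) gives (4R,6R,8S)-4,6,8-tris[(tert-butyldimethylsilyl)oxy]heptadec-1-ene F2. Ozonolysis (O3, CH2Cl2, −78 °C; PPh3) gives (3S,5R,7S)-3,5,7-tris[(tert-butyldimethylsilyl)oxy]hexadecanal F3. Brown allylation with the Ipc2B(allyl) enantiomer that gives the (4S)-carbinol (reagent control; taken to be the (−)-reagent from (+)-α-pinene) gives (4S,6R,8R,10S)-6,8,10-tris[(tert-butyldimethylsilyl)oxy]nonadec-1-en-4-ol F4. Acryloyl chloride with i-Pr2NEt gives (4S,6R,8R,10S)-6,8,10-tris[(tert-butyldimethylsilyl)oxy]nonadec-1-en-4-yl prop-2-enoate F5. Ring-closing metathesis with the second-generation Grubbs catalyst (CH2Cl2, 40 °C) gives (6S)-6-[(2R,4R,6S)-2,4,6-tris[(tert-butyldimethylsilyl)oxy]pentadecyl]-5,6-dihydro-2H-pyran-2-one F6, and HF·pyridine in THF removes the silyl groups to give 17.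

Step 5 (regioselective lithiation–borylation on a tris(boronate)). The risks are attack of 10 at a secondary boron, a mismatched pairing with the existing centres, incomplete or less selective deprotonation of the homoallylic benzoate, and competing allylic deprotonation. The fallback replaces the stoichiometric chiral carbenoid by a catalyst-controlled conjunctive cross-coupling; it sets out from 7 and returns at 12. Vinylmagnesium bromide (1.0 equiv) with NaOTf in THF adds to the least hindered, primary boron to give the bromomagnesium ethenyl ate complex of 7 at its primary (C1) boron F7. Pd(OAc)2 with (Sp,Sp)-M* (the enantiomer of step 2, since the new centre has the same local sense) and vinyl bromide at 40 °C then make C8 migrate from boron to the vinyl α-carbon while the second vinyl group is delivered to the β-carbon, which gives 12 directly.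

Step 2 (conjunctive coupling with the parent vinyl electrophile). The risks are direct transfer of the vinyl group of 5 to palladium (giving buta-1,3-diene instead of the 1,2-shift), loss of the volatile vinyl bromide, and an enantiomeric ratio too low for clean reagent-controlled steps later. The fallback is a catalytic enantioselective Matteson homologation followed by a Grignard substitution; it sets out from 4 and returns at 6. LiCHCl2 (CH2Cl2, n-BuLi, THF, −100 °C) adds to 4 to give lithium 2-(dichloromethyl)-4,4,5,5-tetramethyl-2-nonyl-1,3,2-dioxaborolan-2-uide F8. A chiral lithium–isothiourea–boronate catalyst then removes one enantiotopic chloride during the 1,2-shift and gives 2-[(1R)-1-chlorodecyl]-4,4,5,5-tetramethyl-1,3,2-dioxaborolane F9. Allylmagnesium bromide adds to its boron to give bromomagnesium 2-[(1R)-1-chlorodecyl]-4,4,5,5-tetramethyl-2-(prop-2-en-1-yl)-1,3,2-dioxaborolan-2-uide F10, which on warming rearranges with inversion (allyl migrates, chloride leaves) to 6.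

**Further compounds**

F1 | step 6 | (4R,6R,8S)-heptadec-1-ene-4,6,8-triol | CCCCCCCCC[C@H](O)C[C@@H](O)C[C@H](O)CC=C
F2 | step 6 | (4R,6R,8S)-4,6,8-tris[(tert-butyldimethylsilyl)oxy]heptadec-1-ene | CCCCCCCCC[C@H](O[Si](C)(C)C(C)(C)C)C[C@@H](O[Si](C)(C)C(C)(C)C)C[C@H](O[Si](C)(C)C(C)(C)C)CC=C
F3 | step 6 | (3S,5R,7S)-3,5,7-tris[(tert-butyldimethylsilyl)oxy]hexadecanal | CCCCCCCCC[C@H](O[Si](C)(C)C(C)(C)C)C[C@@H](O[Si](C)(C)C(C)(C)C)C[C@H](O[Si](C)(C)C(C)(C)C)CC=O
F4 | step 6 | (4S,6R,8R,10S)-6,8,10-tris[(tert-butyldimethylsilyl)oxy]nonadec-1-en-4-ol | CCCCCCCCC[C@H](O[Si](C)(C)C(C)(C)C)C[C@@H](O[Si](C)(C)C(C)(C)C)C[C@H](O[Si](C)(C)C(C)(C)C)C[C@@H](O)CC=C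
F5 | step 6 | (4S,6R,8R,10S)-6,8,10-tris[(tert-butyldimethylsilyl)oxy]nonadec-1-en-4-yl prop-2-enoate | CCCCCCCCC[C@H](O[Si](C)(C)C(C)(C)C)C[C@@H](O[Si](C)(C)C(C)(C)C)C[C@H](O[Si](C)(C)C(C)(C)C)C[C@@H](OC(=O)C=C)CC=C
F6 | step 6 | (6S)-6-[(2R,4R,6S)-2,4,6-tris[(tert-butyldimethylsilyl)oxy]pentadecyl]-5,6-dihydro-2H-pyran-2-one | CCCCCCCCC[C@H](O[Si](C)(C)C(C)(C)C)C[C@@H](O[Si](C)(C)C(C)(C)C)C[C@H](O[Si](C)(C)C(C)(C)C)C[C@@H]1CC=CC(=O)O1
F7 | step 5 | bromomagnesium ethenyl ate complex of 7 at its primary (C1) boron | Br[Mg+].CCCCCCCCC[C@H](B1OC(C)(C)C(C)(C)O1)C[C@@H](B1OC(C)(C)C(C)(C)O1)C[B-]1(C=C)OC(C)(C)C(C)(C)O1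
F8 | step 2 | lithium 2-(dichloromethyl)-4,4,5,5-tetramethyl-2-nonyl-1,3,2-dioxaborolan-2-uide | [Li+].CCCCCCCCC[B-]1(C(Cl)Cl)OC(C)(C)C(C)(C)O1
F9 | step 2 | 2-[(1R)-1-chlorodecyl]-4,4,5,5-tetramethyl-1,3,2-dioxaborolane | CCCCCCCCC[C@H](Cl)B1OC(C)(C)C(C)(C)O1
F10 | step 2 | bromomagnesium 2-[(1R)-1-chlorodecyl]-4,4,5,5-tetramethyl-2-(prop-2-en-1-yl)-1,3,2-dioxaborolan-2-uide | Br[Mg+].CCCCCCCCC[C@H](Cl)[B-]1(CC=C)OC(C)(C)C(C)(C)O1
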